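**Assumption:** the target has no stereocentre and is achiral, so it is made simply as the one compound drawn.

## Retrosynthetic overview

1. The benzene ring is the only ring and is bought in already carrying the methyl ester and the methoxy group; no ring is formed and no stereocentre is set.
2. First bond made: the aryl–alkyl C–C bond. Icos-1-ene 1, 9-BBN 2 and methyl 2-bromo-4-methoxybenzoate 3 give, via alkylborane 4, methyl 2-icosyl-4-methoxybenzoate 5 (B-alkyl Suzuki–Miyaura coupling).
3. Key bond, made last: the phenolic C(aryl)–O bond. Ester-directed C–H benzoyloxylation of 5 with dibenzoyl peroxide 6 gives aryl benzoate 7, which is cleaved in the same flask to target 8.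

## Route

Step 1
Reactants: 1 icos-1-ene; 2 9-borabicyclo[3.3.1]nonane (9-BBN); 3 methyl 2-bromo-4-methoxybenzoate
Product: 5 methyl 2-icosyl-4-methoxybenzoate, via B-icosyl-9-BBN 4 (not isolated)
Conditions: 1 (1.3 equiv), 9-BBN (0.5 M in THF, 1.3 equiv), 0 °C to rt, 6 h; then 3 (1.0 equiv), PdCl2(dppf)·CH2Cl2 (3 mol %), 3 M aq. K3PO4 (3 equiv), DMF, 60 °C, 12 h
Reagents that add atoms: none
Why: Anti-Markovnikov hydroboration of the terminal alkene gives the primary alkylborane 4, which undergoes B-alkyl Suzuki–Miyaura coupling with the aryl bromide (oxidative addition to zerovalent palladium is helped by the ortho ester, dppf suppresses β-hydride elimination, and K3PO4 spares the methyl ester); no stereocentre is formed.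

Step 2
Reactants: 5 methyl 2-icosyl-4-methoxybenzoate; 6 dibenzoyl peroxide
Product: 8 methyl 2-hydroxy-6-icosyl-4-methoxybenzoate, via aryl benzoate 7 (not isolated)
Conditions: [Cp*IrCl2]2 (4 mol %), AgNTf2 (16 mol %), PhCO2H (30 mol %), Li2CO3 (30 mol %), (PhCO2)2 (1.3 equiv), ClCH2CH2Cl, 50 °C, dark, 16 h; then pyrrolidine (5 equiv), 0 °C to rt, 1 h; aq. NH4Cl work-up
Reagents that add atoms: dibenzoyl peroxide, O=C(OOC(=O)c1ccccc1)c1ccccc1 (supplies the phenolic oxygen)
Why: Proposed new method: ester-directed ortho C–H benzoyloxylation at a cationic Cp*-iridium carboxylate, in which the ester carbonyl of 5 guides concerted metalation–deprotonation of the only free ortho C–H bond to a five-membered trivalent iridacycle, the O–O bond of 6 adds oxidatively to give a pentavalent aryl iridium bis(benzoate), and C–O reductive elimination releases aryl benzoate 7 (no ortho C–H left, oxygen masked against over-oxidation), after which pyrrolidine cleaves the activated aryl ester by aminolysis while the doubly ortho-substituted methyl ester stays inert; the closest known reaction types are ester-directed ortho C–H amidation at Cp*-iridium catalysts and directed palladium-catalysed C–H benzoyloxylation with diacyl peroxides, and chelation control overrides the innate preference of the anisole ring for attack ortho to the methoxy group; no stereocentre is formed.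

## Compound list

1 | icos-1-ene | C=CCCCCCCCCCCCCCCCCCC | starting material
2 | 9-borabicyclo[3.3.1]nonane (9-BBN, drawn as monomer) | B1C2CCCC1CCC2 | starting material (reagent)
3 | methyl 2-bromo-4-methoxybenzoate | COC(=O)c1ccc(OC)cc1Br | starting material
4 | 9-icosyl-9-borabicyclo[3.3.1]nonane (B-icosyl-9-BBN) | CCCCCCCCCCCCCCCCCCCCB1C2CCCC1CCC2 | intermediate (not isolated)
5 | methyl 2-icosyl-4-methoxybenzoate | CCCCCCCCCCCCCCCCCCCCc1cc(OC)ccc1C(=O)OC | intermediate
6 | dibenzoyl peroxide | O=C(OOC(=O)c1ccccc1)c1ccccc1 | starting material (reagent)
7 | methyl 2-(benzoyloxy)-6-icosyl-4-methoxybenzoate | CCCCCCCCCCCCCCCCCCCCc1cc(OC)cc(OC(=O)c2ccccc2)c1C(=O)OC | intermediate (not isolated)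
8 | methyl 2-hydroxy-6-icosyl-4-methoxybenzoate | CCCCCCCCCCCCCCCCCCCCc1cc(OC)cc(O)c1C(=O)OC | target

## Step count and risks

Total step count: 2.
Longest linear sequence: 2 steps (1 → 5 → 8).

The route has only two steps, so both are ranked; the third entry is the second in-flask stage of step 2.

1. **Step 2, C–O bond-forming stage (the proposed new method).** The ester is a weak directing group, oxidative addition of the peroxide to the iridacycle is untested, and radical or non-directed benzoyloxylation could occur at the benzylic CH2 or at the ring positions ortho to the methoxy group. The fallback uses known chemistry and sets out from 5. Ester-directed ortho C–H borylation ([Ir(OMe)(cod)]2, P[3,5-(CF3)2C6H3]3, B2pin2, octane, 80 °C) gives methyl 2-icosyl-4-methoxy-6-(4,4,5,5-tetramethyl-1,3,2-dioxaborolan-2-yl)benzoate F1. Oxidation of the C–B bond (NaBO3·4H2O, THF/H2O, rt) then gives the phenol, and the fallback comes back to the route at 8.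

2. **Step 1.** Commercial icos-1-ene can carry chain homologues and internal-alkene isomers that would be carried into 5 and are hard to separate; protodeboronation or β-hydride elimination can also lower the yield. The fallback sets out from 3 and purchased 1-bromoicosane (CCCCCCCCCCCCCCCCCCCCBr). Zinc insertion (Zn dust, LiCl, THF, 50 °C) gives icosylzinc bromide F2. Negishi coupling with 3 (Pd(OAc)2 2 mol %, SPhos 4 mol %, THF, rt to 50 °C) then comes back to the route at 5.

3. **Step 2, second stage (debenzoylation in the same flask).** Pyrrolidine meets leftover peroxide and iridium and silver salts, which may give a messy mixture or incomplete cleavage. The fallback sets out from 7, isolated after an aqueous NaHCO3/Na2S2O3 wash and filtration through silica. Methanolysis of the aryl benzoate (K2CO3, MeOH/THF, rt; exchange at the methyl ester is degenerate) comes back to the route at 8. This fallback makes no compound outside the list (F0) and lengthens the route to three steps.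

## Further compounds

F1 | step 2 | methyl 2-icosyl-4-methoxy-6-(4,4,5,5-tetramethyl-1,3,2-dioxaborolan-2-yl)benzoate | CCCCCCCCCCCCCCCCCCCCc1cc(OC)cc(B2OC(C)(C)C(C)(C)O2)c1C(=O)OC
F2 | step 1 | icosylzinc bromide | CCCCCCCCCCCCCCCCCCCC[Zn]Br
F0 | step 2 | none | none
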